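## Retrosynthetic overview

1. Target ⇒ its pentamethyl ether that already carries both ortho-phenols (last step: global O-demethylation).
2. Key disconnection: the two aryl C–O bonds ortho to the ketones ⇒ twofold ketone-directed C–H hydroxylation of a 2,3-bis(4-methoxybenzoyl)-1-arylnaphthalene.
3. Ring B of the naphthalene (C1–C4) ⇒ Diels–Alder reaction of a 1-arylisobenzofuran with a symmetrical (E)-1,4-diarylbut-2-ene-1,4-dione, then loss of water.
4. Isobenzofuran ⇒ lactol from a 2-bromobenzaldehyde and an aryl aldehyde; ene-dione ⇒ anisole and fumaryl chloride.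
5. Ring order: all four benzene rings are bought; the furan ring of the lactol is closed first (transient), then ring B is formed by [4+2] cycloaddition and aromatisation; no ring is formed after that.

Assumption: the SMILES has no stereocentre and no configurationally stable axis, so the target is achiral and is made as that one compound; stereocentres occur only in transient intermediates and are erased.

## Route

Step 1
Reactants: 1 anisole (2.2 equiv); 2 fumaryl chloride
Product: 3 (2E)-1,4-bis(4-methoxyphenyl)but-2-ene-1,4-dione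
Conditions: AlCl3 (2.5 equiv), CH2Cl2, 0 → 23 °C; then ice/aq. HCl
Reagents that add atoms: none
Why: Twofold Friedel–Crafts acylation goes para to the methoxy group of each anisole and carries the E double bond of the diacid chloride through unchanged, so no stereocentre is created.

Step 2
Reactants: 4 2-bromo-4,5-dimethoxybenzaldehyde; 5 4-methoxybenzaldehyde
Product: 9 5,6-dimethoxy-3-(4-methoxyphenyl)-1,3-dihydro-2-benzofuran-1-ol (lactol; racemic cis/trans mixture), via lithium α-amino alkoxide 6 (not isolated), via aryllithium 7 (not isolated), via dilithium dialkoxide 8 (not isolated)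
Conditions: LiN(Me)CH2CH2NMe2 (1.05 equiv; from Me2NCH2CH2NHMe and n-BuLi), THF, –20 °C; n-BuLi (1.1 equiv), –78 °C; 5 (1.2 equiv), –78 → 0 °C; then aq. HCl (pH 4), 0 °C
Reagents that add atoms: none
Why: Comins-type in situ protection of the aldehyde as its α-amino alkoxide allows clean bromine–lithium exchange and 1,2-addition of the aryllithium to 5, and mild acid hydrolysis releases the hydroxy aldehyde, which closes to the five-membered lactol whose two stereocentres form unselectively and are both erased in step 3.

Step 3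
Reactants: 9 5,6-dimethoxy-3-(4-methoxyphenyl)-1,3-dihydro-2-benzofuran-1-ol; 3 (2E)-1,4-bis(4-methoxyphenyl)but-2-ene-1,4-dione (1.2 equiv)
Product: 12 2,3-bis(4-methoxybenzoyl)-6,7-dimethoxy-1-(4-methoxyphenyl)naphthalene, via isobenzofuran 10 (not isolated), via oxa-bridged cycloadduct 11 (not isolated)
Conditions: AcOH (10 mol %), PhMe, 110 °C; then TsOH·H2O (20 mol %), 110 °C, Dean–Stark
Reagents that add atoms: none
Why: Acid-catalysed 1,4-dehydration of the lactol gives the reactive 1-arylisobenzofuran, which the electron-poor symmetrical ene-dione traps at once in a Diels–Alder reaction, and the oxa-bridged adduct then aromatises by acid-catalysed bridge opening and β-elimination of water next to the ketones, which removes all four transient stereocentres.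

Step 4
Reactants: 12 2,3-bis(4-methoxybenzoyl)-6,7-dimethoxy-1-(4-methoxyphenyl)naphthalene
Product: 14 2,3-bis(2-hydroxy-4-methoxybenzoyl)-6,7-dimethoxy-1-(4-methoxyphenyl)naphthalene, via bis(trifluoroacetate) 13 (not isolated)
Conditions: Pd(OCOCF3)2 (10 mol %), PhI(OCOCF3)2 (2.6 equiv, three portions), ClCH2CH2Cl, 70 °C; then H2O/THF, 23 °C
Reagents that add atoms: [bis(trifluoroacetoxy)iodo]benzene, PhI(OCOCF3)2, O=C(OI(OC(=O)C(F)(F)F)c1ccccc1)C(F)(F)F
Why: Proposed new method: a twofold ketone-directed ortho C–H hydroxylation of a vicinal diaroylarene, in which each diaryl ketone oxygen binds divalent palladium, trifluoroacetate-assisted concerted metalation–deprotonation closes a five-membered palladacycle on the anisoyl ring, PhI(OCOCF3)2 oxidises it to tetravalent palladium and C–O reductive elimination gives the aryl trifluoroacetate that water cleaves to the phenol; the anisoyl C–H should be chosen over naphthalene C4–H because the two neighbouring aroyl groups are forced out of the naphthalene plane so that each carbonyl is coplanar only with its anisoyl ring (C4 is further shielded by the peri C5–H), each ring should react once because the ortho trifluoroacetoxy group deactivates it and twists it out of conjugation with the carbonyl, and the phenols stay masked as trifluoroacetates so the oxidant cannot take them on to quinones; the closest known reaction type is the palladium-catalysed ketone-directed ortho-hydroxylation of simple acetophenones and benzophenones at a single site, which has not been shown twofold on a 1,2-diaroylarene with competing ortho C–H positions and oxidisable polymethoxyarene rings; no stereocentre is formed.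

Step 5
Reactants: 14 2,3-bis(2-hydroxy-4-methoxybenzoyl)-6,7-dimethoxy-1-(4-methoxyphenyl)naphthalene
Product: 15 2,3-bis(2,4-dihydroxybenzoyl)-1-(4-hydroxyphenyl)naphthalene-6,7-diol (target)
Conditions: BBr3 (12 equiv), CH2Cl2, –78 → 23 °C; then H2O, 0 °C (under Ar)
Reagents that add atoms: none
Why: BBr3 O-demethylation (boron coordinates each ether oxygen and bromide attacks the methyl group in an SN2 step) cleaves the five aryl methyl ethers without touching the diaryl ketones, and hydrolysis of the aryl borates gives the achiral heptaphenol, which has no stereocentre to set.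

## Compound list

1 | anisole | COc1ccccc1 | starting material
2 | fumaryl chloride, (E) | O=C(Cl)/C=C/C(=O)Cl | starting material
3 | (2E)-1,4-bis(4-methoxyphenyl)but-2-ene-1,4-dione | COc1ccc(cc1)C(=O)/C=C/C(=O)c1ccc(OC)cc1 | intermediate
4 | 2-bromo-4,5-dimethoxybenzaldehyde | COc1cc(Br)c(C=O)cc1OC | starting material
5 | 4-methoxybenzaldehyde | COc1ccc(C=O)cc1 | starting material
6 | lithium (2-bromo-4,5-dimethoxyphenyl){[2-(dimethylamino)ethyl](methyl)amino}methanolate (racemic) | [Li+].[O-]C(N(C)CCN(C)C)c1cc(OC)c(OC)cc1Br | intermediate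
7 | lithium {[2-(dimethylamino)ethyl](methyl)amino}(2-lithio-4,5-dimethoxyphenyl)methanolate (racemic) | [Li+].[O-]C(N(C)CCN(C)C)c1cc(OC)c(OC)cc1[Li] | intermediate
8 | dilithium {[2-(dimethylamino)ethyl](methyl)amino}{4,5-dimethoxy-2-[(4-methoxyphenyl)oxidomethyl]phenyl}methanolate (racemic, diastereomer mixture) | [Li+].[Li+].[O-]C(N(C)CCN(C)C)c1cc(OC)c(OC)cc1C([O-])c1ccc(OC)cc1 | intermediate
9 | 5,6-dimethoxy-3-(4-methoxyphenyl)-1,3-dihydro-2-benzofuran-1-ol (racemic, cis/trans mixture at C1/C3) | COc1ccc(cc1)C1OC(O)c2cc(OC)c(OC)cc12 | intermediate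
10 | 5,6-dimethoxy-1-(4-methoxyphenyl)-2-benzofuran (1-arylisobenzofuran) | COc1ccc(cc1)-c1occ2cc(OC)c(OC)cc12 | intermediate
11 | [6,7-dimethoxy-1-(4-methoxyphenyl)-1,2,3,4-tetrahydro-1,4-epoxynaphthalene-2,3-diyl]bis[(4-methoxyphenyl)methanone] (2,3-trans, racemic, mixture of the two endo/exo diastereomers) | COc1ccc(cc1)C(=O)C1C(C(=O)c2ccc(OC)cc2)C2(c3ccc(OC)cc3)OC1c1cc(OC)c(OC)cc12 | intermediate
12 | 2,3-bis(4-methoxybenzoyl)-6,7-dimethoxy-1-(4-methoxyphenyl)naphthalene | COc1ccc(cc1)C(=O)c1cc2cc(OC)c(OC)cc2c(-c2ccc(OC)cc2)c1C(=O)c1ccc(OC)cc1 | intermediate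
13 | 2,3-bis[4-methoxy-2-(trifluoroacetoxy)benzoyl]-6,7-dimethoxy-1-(4-methoxyphenyl)naphthalene | O=C(c1ccc(OC)cc1OC(=O)C(F)(F)F)c1cc2cc(OC)c(OC)cc2c(-c2ccc(OC)cc2)c1C(=O)c1ccc(OC)cc1OC(=O)C(F)(F)F | intermediate
14 | 2,3-bis(2-hydroxy-4-methoxybenzoyl)-6,7-dimethoxy-1-(4-methoxyphenyl)naphthalene | O=C(c1ccc(OC)cc1O)c1cc2cc(OC)c(OC)cc2c(-c2ccc(OC)cc2)c1C(=O)c1ccc(OC)cc1O | intermediate
15 | 2,3-bis(2,4-dihydroxybenzoyl)-1-(4-hydroxyphenyl)naphthalene-6,7-diol (achiral) | O=C(c1ccc(O)cc1O)c1cc2cc(O)c(O)cc2c(-c2ccc(O)cc2)c1C(=O)c1ccc(O)cc1O | target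

## Step count and risks

Total step count: 5. Longest linear sequence: 4 steps (4 → 9 → 12 → 14 → 15; equally 1 → 3 → 12 → 14 → 15).

The three steps most likely to fail:

Step 4 (the proposed new twofold C–H hydroxylation). The risks are oxidation of the electron-rich methoxyarene rings by the iodane, partial reaction at naphthalene C4–H, or stalling at the mono-phenol. The fallback uses known chemistry only, sets out from 9 (with 2) and comes back at 15; the ortho oxygens are brought in with the dienophile. 1,3-Dimethoxybenzene and 2 (AlCl3, CH2Cl2, –10 °C; Friedel–Crafts acylation at C4 of the arene) give (2E)-1,4-bis(2,4-dimethoxyphenyl)but-2-ene-1,4-dione F1. Lactol 9 is converted as in step 3 into 10, which F1 traps to give the oxa-bridged cycloadduct [6,7-dimethoxy-1-(4-methoxyphenyl)-1,2,3,4-tetrahydro-1,4-epoxynaphthalene-2,3-diyl]bis[(2,4-dimethoxyphenyl)methanone] F2 (not isolated). TsOH dehydrates it to 2,3-bis(2,4-dimethoxybenzoyl)-6,7-dimethoxy-1-(4-methoxyphenyl)naphthalene F3. BBr3 (16 equiv, CH2Cl2, –78 → 23 °C) then cleaves all seven methyl ethers and gives 15 directly.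

Step 3 (isobenzofuran Diels–Alder/aromatisation cascade). The risks are oligomerisation of the isobenzofuran and acid ionisation of the doubly benzylic C–O bond of 9 or 11. The fallback sets out from 4 and 3 and comes back at 12; it is a base-mediated double aldol benzannulation that avoids the isobenzofuran. Aryllithium 7, made from 4 via 6 exactly as in step 2, is acylated with commercial N-methoxy-N-methyl-4-methoxybenzamide (Weinreb ketone synthesis), and aqueous HCl gives 4,5-dimethoxy-2-(4-methoxybenzoyl)benzaldehyde F4. Zn dust in AcOH at 80 °C reduces the C=C bond of 3 to give 1,4-bis(4-methoxyphenyl)butane-1,4-dione F5. KOH in EtOH at 78 °C condenses F5 first with the aldehyde of F4 (Knoevenagel-type aldol condensation) and then intramolecularly with its diaryl ketone (aldol condensation with aromatisation) to give 12.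

Step 2 (one-pot protection/exchange/addition). The risks are incomplete bromine–lithium exchange, butylation of 7, or ionisation of the diarylcarbinol on acidic work-up. The fallback sets out from 4 and comes back at 9; a carboxylate replaces the aldehyde as the internal protecting group. NaClO2/NaH2PO4/2-methylbut-2-ene in t-BuOH/H2O (Pinnick oxidation) converts 4 into 2-bromo-4,5-dimethoxybenzoic acid F6. n-BuLi (2.1 equiv, THF, –90 °C; Parham-type exchange on the carboxylate) gives lithium 2-lithio-4,5-dimethoxybenzoate F7. F7 adds to 5 and lactonises on acidification to 5,6-dimethoxy-3-(4-methoxyphenyl)-2-benzofuran-1(3H)-one F8. i-Bu2AlH (1.1 equiv, CH2Cl2, –78 °C) reduces this phthalide to lactol 9.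

## Further compounds

F1 | step 4 | (2E)-1,4-bis(2,4-dimethoxyphenyl)but-2-ene-1,4-dione | COc1ccc(c(OC)c1)C(=O)/C=C/C(=O)c1ccc(OC)cc1OC
F2 | step 4 | [6,7-dimethoxy-1-(4-methoxyphenyl)-1,2,3,4-tetrahydro-1,4-epoxynaphthalene-2,3-diyl]bis[(2,4-dimethoxyphenyl)methanone] (2,3-trans, racemic, endo/exo mixture) | COc1ccc(c(OC)c1)C(=O)C1C(C(=O)c2ccc(OC)cc2OC)C2(c3ccc(OC)cc3)OC1c1cc(OC)c(OC)cc12
F3 | step 4 | 2,3-bis(2,4-dimethoxybenzoyl)-6,7-dimethoxy-1-(4-methoxyphenyl)naphthalene | COc1ccc(c(OC)c1)C(=O)c1cc2cc(OC)c(OC)cc2c(-c2ccc(OC)cc2)c1C(=O)c1ccc(OC)cc1OC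
F4 | step 3 | 4,5-dimethoxy-2-(4-methoxybenzoyl)benzaldehyde | COc1ccc(cc1)C(=O)c1cc(OC)c(OC)cc1C=O
F5 | step 3 | 1,4-bis(4-methoxyphenyl)butane-1,4-dione | COc1ccc(cc1)C(=O)CCC(=O)c1ccc(OC)cc1
F6 | step 2 | 2-bromo-4,5-dimethoxybenzoic acid | COc1cc(Br)c(C(=O)O)cc1OC
F7 | step 2 | lithium 2-lithio-4,5-dimethoxybenzoate | [Li+].[O-]C(=O)c1cc(OC)c(OC)cc1[Li]
F8 | step 2 | 5,6-dimethoxy-3-(4-methoxyphenyl)-2-benzofuran-1(3H)-one (racemic) | COc1ccc(cc1)C1OC(=O)c2cc(OC)c(OC)cc12
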